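## The problem

The target is a resveratrol tetramer built from three oxygen heterocycles. Ring A is an aromatic 2,3-diarylbenzofuran; its C4 is joined through an E-ethene bridge to C5 of ring B, a trans-2,3-diaryl-2,3-dihydrobenzofuran; C3 of ring B is bonded directly to C4 of ring C, a second trans-2,3-diaryl-2,3-dihydrobenzofuran.

There are four stereocentres: C2 and C3 of ring B (2R,3R) and C2 and C3 of ring C (2S,3S). Within each ring C3 can control C2, because the 4-oxybenzylic C2–O bond ionises reversibly under acid and the trans isomer is the stable one. The two C3 centres cannot be corrected once made. That of ring C has to be set relative to ring B across a single, freely rotating C(sp3)–C(aryl) bond, so only weak remote induction or an external chiral catalyst is available. The bond from ring B to ring C also sits at the most crowded carbon of ring C, between C3a and C5.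

Nine free phenols make the final compound sensitive to oxidation, so they must stay masked to the end. Hydrogenolysis is excluded by the alkene and by the benzylic C2–O bonds. Strong acid threatens the stilbene, which can close onto the neighbouring 3,5-dioxygenated ring on C3 of ring A.

The feature that opens the synthesis is that the benzene ring of ring C (C3a to C7a, with O1 on C7a and a hydroxyl on C6) is nothing more than the 3,5-dihydroxyphenyl group on C3 of ring B. C2–C3 of ring C with its two aryl groups is the alkene of resveratrol. Ring C can therefore be laid onto a ring B resorcinol by joining C3 to C3a and O1 to C2 in one oxidative event.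

## Retrosynthesis

**Unmasking (26 from 25).** Only eight O–methyl bonds are cut. Methyl ethers are preferred to benzyl or silyl groups because stilbene 14 is sold as its trimethyl ether and because they survive organomagnesium, carbene, photoredox and palladium chemistry. The forward step needs a Lewis-acid demethylation that spares two dihydrofurans and the E-alkene. Both dihydrofurans are by then in their thermodynamic trans form, so reversible C2–O ionisation does no stereochemical harm.

**The bridge (25 from 15 and 24).** The bond between C5 of ring B and the ethene carbon is cut, a Mizoroki–Heck disconnection. Cutting the C=C bond itself would require a benzylic phosphorus handle on the half that carries all four stereocentres. Cutting at C4 of ring A would place a styrene on that half during the radical-cation step. With the chosen cut, 15 needs only an aryl bromide, inert to all earlier chemistry and present from starting material 1, and the molecule falls into two halves of similar size. The forward reaction must give the E-alkene from an electron-rich aryl bromide in the presence of one free phenol.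

**Ring C (15 from 13 and 14).** C3–C3a and O1–C2 of ring C are cut together, which removes one ring, two skeletal bonds and two stereocentres and leaves resorcinol 13 and the purchased stilbene 14. The neighbouring cuts are less attractive. Cutting C2–C3 of ring C would demand an aroyl group placed ortho to the ring B substituent and some six further operations. Cutting the ring B–ring C bond would mean arylating a stereogenic benzylic carbon with a hindered arene. The forward step must select the resorcinol carbon ortho to the side chain, bond it to the alkene carbon bearing the 3,5-dimethoxyphenyl group, and distinguish the two faces under the influence of C3 of ring B. The last point is the unproven one.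

**Ring B (13 from 12, 11, 10 and 9).** Compound 13 comes from bis-silyl ether 12 by desilylation, and 12 from its cis isomer 11 by epimerisation at C2. In 11 the C2–C3 bond is cut, which leads to diaryldiazomethane 10 and hydrazone 9. Insertion of a donor/donor rhodium carbene into the benzylic ether C–H sets C3 under catalyst control. A second phenol–stilbene annulation would offer no control of absolute configuration here. The forward sequence has to deliver C3 as R and then move C2 to the trans position without touching C3.

**The benzophenone (9 from 8, 7, 6, 5 and 3).** Hydrazone 9 comes from ketone 8, and 8 from carbinol 7. Cutting the aryl–carbinol bond gives aldehyde 3 (from 1 and 2) and arylmagnesium reagent 6 (from 5, itself from 4). Silyl ethers on the resorcinol are orthogonal to the methyl ethers and tolerate every step up to their removal.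

**Ring A (24 from 23, 22 and 21, and these from 19, 20, 18, 16 and 17).** The vinyl group is traced through aldehyde 23 and alcohol 22 to ester 21. Cutting the C2–aryl bond of 21 gives 19 and 20 (direct arylation). Cutting C3–C3a of 19 gives aryloxy ketone 18 (cyclodehydration), which is the ether of 16 and 17. The forward cyclisation must close ortho to the ester, para to the methoxy group.

## Roads not taken

**Alternative 1:** The benzene ring of ring A is cut (C3a–C4, C4–C5, C6–C7, C7–C7a).
- Forward step: furyl diazomethyl ketone A2 is irradiated with ethoxyacetylene A3. A Wolff shift forms C7–C7a, [2+2] addition to the alkyne forms C4–C5 and C6–C7, and four-electron opening followed by six-electron closure onto the furan forms C3a–C4. The product is benzofuranol A1.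
- Merits: the substitution pattern is fixed by mechanism, and the C4 hydroxyl is a direct handle for sulfonylation and coupling. The 6-ethoxy group would fall with the methyl ethers.
- Weak points: A2 needs a 2,4,5-trisubstituted furan with both aryl groups and a diazoketone, which is several steps and a photolysis. The strategic step is also spent on the only part of the molecule that has no stereocentre; rings B and C remain unsolved.
- Comparison: this road is better than step 11 of the chosen plan on regiochemical certainty for ring A. The chosen plan sets against it purchased building blocks, conventional steps, and a key step that addresses ring C, where the difficulty lies.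

**Alternative 2:** The benzene ring of ring C is cut (C4–C5 and C3a–C7a).
- Forward step: ynone A5 and diene A6 undergo Diels–Alder addition and aromatisation to A4. The aroyl group then sits unambiguously ortho to the ring B substituent, next to a free hydroxyl.
- Completion: ring C would be closed as in steps 5–7 of the chosen route (etherification with 2, hydrazone, diazo compound, carbene insertion, epimerisation).
- Merits: there is no site-selectivity question on a resorcinol, and ring C's stereocentres are set by a chiral catalyst, not by remote induction. In both respects this road is better than the chosen one.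
- Weak points: A5 needs an enantiopure 3-alkynyl dihydrobenzofuran, which the aryl/aryl carbene entry to ring B does not give, and its propargylic C3–H next to the ynone is prone to epimerisation. Five or six operations follow the cycloaddition, where the chosen plan needs one.
- Comparison: the chosen plan sets brevity and a purchased two-carbon partner against the better stereocontrol. The fallback for step 9 borrows the carbene end game of this alternative.

**Alternative 3:** C3–C3a and O1–C2 of ring B are cut.
- Forward step: 1,4-benzoquinone A9 is activated by a chiral phosphoric acid and attacked by stilbene A8 at the carbon remote from the 4-methoxyphenyl group. The quinone oxygen closes on the benzylic carbon to give phenol A7.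
- Merits: it is as convergent as the chosen plan, and a catalyst sits at the reacting centres of ring B. The C5 hydroxyl of A7 could be sulfonylated for the bridge-forming coupling.
- Weak points: A8 already contains ring C with both stereocentres in enantiopure form, so the ring C problem is only moved back. The nucleophilic carbon of A8 is flanked by an ortho-disubstituted arene. A plain stilbene offers the acid no hydrogen-bond anchor, so enantiocontrol would have to override substrate bias. Quinone redox chemistry and [2+2] adducts compete.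
- Comparison: catalyst control of ring B is matched in the chosen plan by the carbene insertion, which is established on this ring system. The chosen plan then stakes only ring C on induction, with 14 as a purchased partner.

Key step: step 9

Assumption: Rh2(R-PTAD)4 is taken to give the (3R) configuration at the new diarylmethine carbon, as in the closest donor/donor carbene insertions into 4-methoxybenzyl aryl ethers; if the sense proves opposite, Rh2(S-PTAD)4 is used instead.

## Route

Step 1
Reactants: 1 5-bromo-2-hydroxybenzaldehyde; 2 4-methoxybenzyl chloride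
Product: 3 5-bromo-2-[(4-methoxybenzyl)oxy]benzaldehyde
Conditions: K2CO3, KI (cat.), DMF, 60 °C
Reagents that add atoms: none
Why: Williamson ether synthesis; the phenoxide displaces the benzylic chloride, the aldehyde and the aryl bromide are inert, and the benzylic CH2 installed here is the later C2 of ring B.

Step 2
Reactants: 4 5-bromoresorcinol
Product: 5 1-bromo-3,5-bis(triisopropylsilyloxy)benzene
Conditions: TIPSCl, imidazole, DMF, rt
Reagents that add atoms: triisopropylsilyl chloride, CC(C)[Si](Cl)(C(C)C)C(C)C
Why: Standard silylation of phenols; the bulky aryl silyl ethers should survive magnesium, hydrazine, MnO2, the carbene step and trifluoroacetic acid, and are removable by fluoride without touching methyl ethers.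

Step 3
Reactants: 5 1-bromo-3,5-bis(triisopropylsilyloxy)benzene; 3 5-bromo-2-[(4-methoxybenzyl)oxy]benzaldehyde
Product: 7 {5-bromo-2-[(4-methoxybenzyl)oxy]phenyl}[3,5-bis(triisopropylsilyloxy)phenyl]methanol (racemic), via the arylmagnesium bromide 6 (not isolated)
Conditions: Mg turnings, THF, 50 °C; solution of 6 decanted from excess Mg; then 3, THF, −20 → 0 °C; H2O
Reagents that add atoms: none
Why: Grignard addition to an aldehyde; 1,2-addition at low temperature is much faster than halogen–magnesium exchange with the aryl bromide of 3, and the carbinol stereocentre is erased in step 4.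

Step 4
Reactants: 7 {5-bromo-2-[(4-methoxybenzyl)oxy]phenyl}[3,5-bis(triisopropylsilyloxy)phenyl]methanol
Product: 8 {5-bromo-2-[(4-methoxybenzyl)oxy]phenyl}[3,5-bis(triisopropylsilyloxy)phenyl]methanone
Conditions: MnO2, CH2Cl2, rt
Reagents that add atoms: none
Why: MnO2 oxidation of a doubly benzylic alcohol; benzyl ether, silyl ethers and aryl bromide are not affected.

Step 5
Reactants: 8 {5-bromo-2-[(4-methoxybenzyl)oxy]phenyl}[3,5-bis(triisopropylsilyloxy)phenyl]methanone
Product: 9 hydrazone of 8, {5-bromo-2-[(4-methoxybenzyl)oxy]phenyl}[3,5-bis(triisopropylsilyloxy)phenyl]methanone hydrazone (E/Z mixture)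
Conditions: N2H4·H2O, AcOH (cat.), EtOH, 80 °C
Reagents that add atoms: hydrazine, NN
Why: Acid-catalysed condensation of a diaryl ketone with excess hydrazine to the N-unsubstituted hydrazone; the excess suppresses azine formation and the hindered aryl silyl ethers should withstand the conditions.

Step 6
Reactants: 9 hydrazone of 8
Product: 11 (2S,3R)-5-bromo-3-[3,5-bis(triisopropylsilyloxy)phenyl]-2-(4-methoxyphenyl)-2,3-dihydro-1-benzofuran (cis), via the diaryldiazomethane 10 (not isolated)
Conditions: MnO2, CH2Cl2, 0 °C, filtration; then Rh2(R-PTAD)4 (1 mol%), CH2Cl2, 0 °C → rt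
Reagents that add atoms: none
Why: Hydrazone dehydrogenation followed by intramolecular C–H insertion of a donor/donor rhodium carbene into the benzylic ether CH2 (five-membered ring); the concerted insertion places the two aryl groups cis, and the chiral carboxylate ligands select the enantiotopic hydrogen and so set C3 as R, with C2 following as S.

Step 7
Reactants: 11 (2S,3R)-5-bromo-3-[3,5-bis(triisopropylsilyloxy)phenyl]-2-(4-methoxyphenyl)-2,3-dihydro-1-benzofuran
Product: 12 (2R,3R)-5-bromo-3-[3,5-bis(triisopropylsilyloxy)phenyl]-2-(4-methoxyphenyl)-2,3-dihydro-1-benzofuran (trans)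
Conditions: TFA, CH2Cl2, 0 °C
Reagents that add atoms: none
Why: Acid-mediated epimerisation; the C2–O bond ionises reversibly to a 4-methoxybenzylic cation and the phenol recloses to the more stable trans isomer, so only C2 inverts and C3 keeps the configuration set in step 6.

Step 8
Reactants: 12 (2R,3R)-5-bromo-3-[3,5-bis(triisopropylsilyloxy)phenyl]-2-(4-methoxyphenyl)-2,3-dihydro-1-benzofuran
Product: 13 5-[(2R,3R)-5-bromo-2-(4-methoxyphenyl)-2,3-dihydro-1-benzofuran-3-yl]benzene-1,3-diol
Conditions: TBAF, AcOH, THF, 0 °C
Reagents that add atoms: none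
Why: Fluoride cleavage of aryl silyl ethers; buffering with acetic acid keeps the electron-rich resorcinol from standing as a phenoxide, and no stereocentre is involved.

Step 9
Reactants: 13 5-[(2R,3R)-5-bromo-2-(4-methoxyphenyl)-2,3-dihydro-1-benzofuran-3-yl]benzene-1,3-diol; 14 (E)-3,4',5-trimethoxystilbene
Product: 15 (2S,3S)-4-[(2R,3R)-5-bromo-2-(4-methoxyphenyl)-2,3-dihydro-1-benzofuran-3-yl]-3-(3,5-dimethoxyphenyl)-2-(4-methoxyphenyl)-2,3-dihydro-1-benzofuran-6-ol
Conditions: Ru(bpz)3(PF6)2 (2 mol%), (NH4)2S2O8 (2 equiv), 14 (1.5 equiv, in portions), degassed MeCN, blue LEDs, rt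
Reagents that add atoms: none
Why: Proposed new method: the excited ruthenium complex is quenched oxidatively by persulfate, and the trivalent ruthenium species so formed, together with the sulfate radical anion, takes one electron from 14, the most easily oxidised π-system present. The resorcinol carbon of 13 ortho to the ring B substituent (para to one hydroxyl, ortho to the other) adds to the alkene carbon bearing the 3,5-dimethoxyphenyl group, which leaves a 4-methoxybenzylic radical, and proton loss restores the arene (C3–C3a bond). A second one-electron oxidation gives the 4-methoxybenzylic cation, which the adjacent phenol oxygen captures in a 5-exo-trig closure (O1–C2 bond), completing the dihydrofuran of ring C. The closest known reaction type is the photoredox oxidative [3+2] cycloaddition of 4-alkoxyphenols with electron-rich styrenes under this catalyst and oxidant, in which the phenol is the oxidised partner; a meta-dioxygenated phenol with a stilbene, and the inverted order of oxidation, have not been shown. C3 of ring C is fixed in the C–C bond formation, where the resorcinol ring has its two faces differentiated by the C2–H side and the fused benzo ring of ring B; this bias from C3 of ring B has to favour the (3S) adduct, the induction is expected to be modest, and the other diastereomer would be removed by chromatography. C2 follows trans to C3 because the closing cation sets the aryl groups anti, and any cis isomer can equilibrate through reversible C2–O ionisation in the hydrogensulfate-acidified medium. Site selectivity rests on the two homotopic ortho positions being para-activated by a hydroxyl, whereas the carbon between the hydroxyls is only ortho-activated; a second annulation is held back because the para-activated carbon next to the remaining hydroxyl of 15 is buried beside ring B, and because 14 is added in portions.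

Step 10
Reactants: 16 methyl 3-hydroxy-5-methoxybenzoate; 17 2-bromo-1-(3,5-dimethoxyphenyl)ethan-1-one
Product: 18 methyl 3-[2-(3,5-dimethoxyphenyl)-2-oxoethoxy]-5-methoxybenzoate
Conditions: K2CO3, acetone, reflux
Reagents that add atoms: none
Why: Williamson ether synthesis with an α-bromo ketone, a highly reactive alkylating agent towards phenoxide.

Step 11
Reactants: 18 methyl 3-[2-(3,5-dimethoxyphenyl)-2-oxoethoxy]-5-methoxybenzoate
Product: 19 methyl 3-(3,5-dimethoxyphenyl)-6-methoxy-1-benzofuran-4-carboxylate
Conditions: Bi(OTf)3 (10 mol%), CH2Cl2, reflux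
Reagents that add atoms: none
Why: Lewis-acid cyclodehydration of an α-aryloxy ketone (intramolecular Friedel–Crafts hydroxyalkylation, then loss of water); attack by the ring carbon para to the methoxy group, which lies ortho to the ester, gives the 4-carboxylate, as known for this substitution pattern.

Step 12
Reactants: 19 methyl 3-(3,5-dimethoxyphenyl)-6-methoxy-1-benzofuran-4-carboxylate; 20 4-bromoanisole
Product: 21 methyl 3-(3,5-dimethoxyphenyl)-6-methoxy-2-(4-methoxyphenyl)-1-benzofuran-4-carboxylate
Conditions: Pd(OAc)2 (5 mol%), PCy3·HBF4 (10 mol%), PivOH (30 mol%), K2CO3, DMA, 110 °C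
Reagents that add atoms: none
Why: Palladium-catalysed direct C–H arylation by concerted metalation–deprotonation with pivalate; C2 is the only C–H on the furan ring and the most acidic one in the molecule.

Step 13
Reactants: 21 methyl 3-(3,5-dimethoxyphenyl)-6-methoxy-2-(4-methoxyphenyl)-1-benzofuran-4-carboxylate
Product: 22 [3-(3,5-dimethoxyphenyl)-6-methoxy-2-(4-methoxyphenyl)-1-benzofuran-4-yl]methanol
Conditions: LiAlH4, THF, 0 °C
Reagents that add atoms: none
Why: Hydride reduction of an aryl ester to the benzylic alcohol; nothing else in the molecule is reducible.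

Step 14
Reactants: 22 [3-(3,5-dimethoxyphenyl)-6-methoxy-2-(4-methoxyphenyl)-1-benzofuran-4-yl]methanol
Product: 23 3-(3,5-dimethoxyphenyl)-6-methoxy-2-(4-methoxyphenyl)-1-benzofuran-4-carbaldehyde
Conditions: MnO2, CH2Cl2, rt
Reagents that add atoms: none
Why: MnO2 oxidation of a benzylic alcohol stops at the aldehyde, and the neutral conditions avoid acid-induced closure of the aldehyde onto the neighbouring dimethoxyphenyl ring.

Step 15
Reactants: 23 3-(3,5-dimethoxyphenyl)-6-methoxy-2-(4-methoxyphenyl)-1-benzofuran-4-carbaldehyde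
Product: 24 3-(3,5-dimethoxyphenyl)-4-ethenyl-6-methoxy-2-(4-methoxyphenyl)-1-benzofuran
Conditions: Ph3PCH3Br, KOt-Bu, THF, 0 °C → rt
Reagents that add atoms: methyltriphenylphosphonium bromide, C[P+](c1ccccc1)(c1ccccc1)c1ccccc1.[Br-]
Why: Wittig methylenation of an aromatic aldehyde with the non-stabilised ylide; no stereochemical issue arises.

Step 16
Reactants: 15 (2S,3S)-4-[(2R,3R)-5-bromo-2-(4-methoxyphenyl)-2,3-dihydro-1-benzofuran-3-yl]-3-(3,5-dimethoxyphenyl)-2-(4-methoxyphenyl)-2,3-dihydro-1-benzofuran-6-ol; 24 3-(3,5-dimethoxyphenyl)-4-ethenyl-6-methoxy-2-(4-methoxyphenyl)-1-benzofuran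
Product: 25 (2R,3R)-3-[(2S,3S)-3-(3,5-dimethoxyphenyl)-6-hydroxy-2-(4-methoxyphenyl)-2,3-dihydro-1-benzofuran-4-yl]-5-{(E)-2-[3-(3,5-dimethoxyphenyl)-6-methoxy-2-(4-methoxyphenyl)-1-benzofuran-4-yl]ethenyl}-2-(4-methoxyphenyl)-2,3-dihydro-1-benzofuran
Conditions: Pd2(dba)3 (2.5 mol%), P(t-Bu)3·HBF4 (10 mol%), Cy2NMe, 1,4-dioxane, 90 °C
Reagents that add atoms: none
Why: Mizoroki–Heck coupling; zerovalent palladium with the bulky electron-rich phosphine adds to the electron-rich aryl bromide, the aryl group is delivered to the terminal alkene carbon, and syn β-hydride elimination gives the E-stilbene; the free phenol and the four stereocentres are not involved under the mild amine base.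

Step 17
Reactants: 25 the octamethyl ether named in step 16
Product: 26 (2R,3R)-3-[(2S,3S)-3-(3,5-dihydroxyphenyl)-6-hydroxy-2-(4-hydroxyphenyl)-2,3-dihydro-1-benzofuran-4-yl]-5-{(E)-2-[3-(3,5-dihydroxyphenyl)-6-hydroxy-2-(4-hydroxyphenyl)-1-benzofuran-4-yl]ethenyl}-2-(4-hydroxyphenyl)-2,3-dihydro-1-benzofuran (CNP0135983.1)
Conditions: BBr3 (20 equiv), CH2Cl2, −78 °C → rt; then MeOH/H2O, 0 °C
Reagents that add atoms: none
Why: Lewis-acid demethylation of aryl methyl ethers (O–B coordination, bromide attack at methyl, hydrolysis of the aryl borates), the usual last step for permethylated resveratrol oligomers; both dihydrofurans are already trans, so reversible C2–O ionisation cannot change the configuration.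

## Compound list

1 | 5-bromo-2-hydroxybenzaldehyde | O=Cc1cc(Br)ccc1O | starting material
2 | 4-methoxybenzyl chloride | COc1ccc(CCl)cc1 | starting material
3 | 5-bromo-2-[(4-methoxybenzyl)oxy]benzaldehyde | O=Cc1cc(Br)ccc1OCc1ccc(OC)cc1 | intermediate
4 | 5-bromoresorcinol | Oc1cc(O)cc(Br)c1 | starting material
5 | 1-bromo-3,5-bis(triisopropylsilyloxy)benzene | CC(C)[Si](Oc1cc(Br)cc(O[Si](C(C)C)(C(C)C)C(C)C)c1)(C(C)C)C(C)C | intermediate
6 | 3,5-bis(triisopropylsilyloxy)phenylmagnesium bromide | CC(C)[Si](Oc1cc([Mg]Br)cc(O[Si](C(C)C)(C(C)C)C(C)C)c1)(C(C)C)C(C)C | intermediate (not isolated)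
7 | {5-bromo-2-[(4-methoxybenzyl)oxy]phenyl}[3,5-bis(triisopropylsilyloxy)phenyl]methanol (racemic) | COc1ccc(COc2ccc(Br)cc2C(O)c2cc(O[Si](C(C)C)(C(C)C)C(C)C)cc(O[Si](C(C)C)(C(C)C)C(C)C)c2)cc1 | intermediate
8 | {5-bromo-2-[(4-methoxybenzyl)oxy]phenyl}[3,5-bis(triisopropylsilyloxy)phenyl]methanone | COc1ccc(COc2ccc(Br)cc2C(=O)c2cc(O[Si](C(C)C)(C(C)C)C(C)C)cc(O[Si](C(C)C)(C(C)C)C(C)C)c2)cc1 | intermediate
9 | hydrazone of 8 | COc1ccc(COc2ccc(Br)cc2C(=NN)c2cc(O[Si](C(C)C)(C(C)C)C(C)C)cc(O[Si](C(C)C)(C(C)C)C(C)C)c2)cc1 | intermediate
10 | 4-bromo-2-{diazo[3,5-bis(triisopropylsilyloxy)phenyl]methyl}-1-[(4-methoxybenzyl)oxy]benzene | COc1ccc(COc2ccc(Br)cc2C(=[N+]=[N-])c2cc(O[Si](C(C)C)(C(C)C)C(C)C)cc(O[Si](C(C)C)(C(C)C)C(C)C)c2)cc1 | intermediate (not isolated)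
11 | (2S,3R)-5-bromo-3-[3,5-bis(triisopropylsilyloxy)phenyl]-2-(4-methoxyphenyl)-2,3-dihydro-1-benzofuran (cis) | Brc1ccc2c(c1)[C@@H](c1cc(O[Si](C(C)C)(C(C)C)C(C)C)cc(O[Si](C(C)C)(C(C)C)C(C)C)c1)[C@@H](c1ccc(OC)cc1)O2 | intermediate
12 | (2R,3R)-5-bromo-3-[3,5-bis(triisopropylsilyloxy)phenyl]-2-(4-methoxyphenyl)-2,3-dihydro-1-benzofuran (trans) | Brc1ccc2c(c1)[C@@H](c1cc(O[Si](C(C)C)(C(C)C)C(C)C)cc(O[Si](C(C)C)(C(C)C)C(C)C)c1)[C@H](c1ccc(OC)cc1)O2 | intermediate
13 | 5-[(2R,3R)-5-bromo-2-(4-methoxyphenyl)-2,3-dihydro-1-benzofuran-3-yl]benzene-1,3-diol | Brc1ccc2c(c1)[C@@H](c1cc(O)cc(O)c1)[C@H](c1ccc(OC)cc1)O2 | intermediate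
14 | (E)-3,4',5-trimethoxystilbene | COc1ccc(/C=C/c2cc(OC)cc(OC)c2)cc1 | starting material
15 | (2S,3S)-4-[(2R,3R)-5-bromo-2-(4-methoxyphenyl)-2,3-dihydro-1-benzofuran-3-yl]-3-(3,5-dimethoxyphenyl)-2-(4-methoxyphenyl)-2,3-dihydro-1-benzofuran-6-ol | Brc1ccc2c(c1)[C@@H](c1cc(O)cc3c1[C@H](c1cc(OC)cc(OC)c1)[C@@H](c1ccc(OC)cc1)O3)[C@H](c1ccc(OC)cc1)O2 | intermediate
16 | methyl 3-hydroxy-5-methoxybenzoate | COC(=O)c1cc(O)cc(OC)c1 | starting material
17 | 2-bromo-1-(3,5-dimethoxyphenyl)ethan-1-one | COc1cc(OC)cc(C(=O)CBr)c1 | starting material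
18 | methyl 3-[2-(3,5-dimethoxyphenyl)-2-oxoethoxy]-5-methoxybenzoate | COC(=O)c1cc(OC)cc(OCC(=O)c2cc(OC)cc(OC)c2)c1 | intermediate
19 | methyl 3-(3,5-dimethoxyphenyl)-6-methoxy-1-benzofuran-4-carboxylate | COC(=O)c1cc(OC)cc2occ(-c3cc(OC)cc(OC)c3)c12 | intermediate
20 | 4-bromoanisole | COc1ccc(Br)cc1 | starting material
21 | methyl 3-(3,5-dimethoxyphenyl)-6-methoxy-2-(4-methoxyphenyl)-1-benzofuran-4-carboxylate | COC(=O)c1cc(OC)cc2oc(-c3ccc(OC)cc3)c(-c3cc(OC)cc(OC)c3)c12 | intermediate
22 | [3-(3,5-dimethoxyphenyl)-6-methoxy-2-(4-methoxyphenyl)-1-benzofuran-4-yl]methanol | OCc1cc(OC)cc2oc(-c3ccc(OC)cc3)c(-c3cc(OC)cc(OC)c3)c12 | intermediate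
23 | 3-(3,5-dimethoxyphenyl)-6-methoxy-2-(4-methoxyphenyl)-1-benzofuran-4-carbaldehyde | O=Cc1cc(OC)cc2oc(-c3ccc(OC)cc3)c(-c3cc(OC)cc(OC)c3)c12 | intermediate
24 | 3-(3,5-dimethoxyphenyl)-4-ethenyl-6-methoxy-2-(4-methoxyphenyl)-1-benzofuran | C=Cc1cc(OC)cc2oc(-c3ccc(OC)cc3)c(-c3cc(OC)cc(OC)c3)c12 | intermediate
25 | (2R,3R)-3-[(2S,3S)-3-(3,5-dimethoxyphenyl)-6-hydroxy-2-(4-methoxyphenyl)-2,3-dihydro-1-benzofuran-4-yl]-5-{(E)-2-[3-(3,5-dimethoxyphenyl)-6-methoxy-2-(4-methoxyphenyl)-1-benzofuran-4-yl]ethenyl}-2-(4-methoxyphenyl)-2,3-dihydro-1-benzofuran | COc1ccc(-c2oc3cc(OC)cc(/C=C/c4ccc5c(c4)[C@@H](c4cc(O)cc6c4[C@H](c4cc(OC)cc(OC)c4)[C@@H](c4ccc(OC)cc4)O6)[C@H](c4ccc(OC)cc4)O5)c3c2-c2cc(OC)cc(OC)c2)cc1 | intermediate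
26 | (2R,3R)-3-[(2S,3S)-3-(3,5-dihydroxyphenyl)-6-hydroxy-2-(4-hydroxyphenyl)-2,3-dihydro-1-benzofuran-4-yl]-5-{(E)-2-[3-(3,5-dihydroxyphenyl)-6-hydroxy-2-(4-hydroxyphenyl)-1-benzofuran-4-yl]ethenyl}-2-(4-hydroxyphenyl)-2,3-dihydro-1-benzofuran (CNP0135983.1) | Oc1ccc(-c2oc3cc(O)cc(/C=C/c4ccc5c(c4)[C@@H](c4cc(O)cc6c4[C@H](c4cc(O)cc(O)c4)[C@@H](c4ccc(O)cc4)O6)[C@H](c4ccc(O)cc4)O5)c3c2-c2cc(O)cc(O)c2)cc1 | target

## Step count and risk

Total step count: 17. Longest linear sequence: 10 steps (steps 1, 3, 4, 5, 6, 7, 8, 9, 16, 17 from 1; the same length from 4 through step 2). The ring A branch (steps 10–15) is six steps and joins at step 16.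

**Step 9 (key step, proposed new method).** Three things may go wrong.
- Facial discrimination may be poor, because C3 of ring B acts only through a rotating aryl bond.
- The bond may form at the carbon between the hydroxyls, or oxygen may attack first and give the regioisomeric dihydrofuran.
- The stilbene radical cation may couple with itself, or the phenolic product may be oxidised further.

The fallback uses known reactions only, sets out from 13 and returns at 15 through a second, catalyst-controlled carbene insertion. Compound 13 is alkylated with 2 (K2CO3, DMF) to the bis(4-methoxybenzyl) ether F1. Vilsmeier–Haack formylation (POCl3, DMF) at the ring carbon ortho to the ring B substituent and para to an alkoxy group gives aldehyde F2. Addition of 3,5-dimethoxyphenylmagnesium bromide gives carbinol F3, MnO2 gives benzophenone F4, and hydrazine gives hydrazone F5. MnO2 followed by Rh2(S-PTAD)4 converts F5, through the diazo compound F6 (not isolated), by insertion into the CH2 of the ortho 4-methoxybenzyl ether, into the cis ring C compound F7. Trifluoroacetic acid with 1,3-dimethoxybenzene as cation scavenger then removes the remaining 4-methoxybenzyl group and epimerises C2 of ring C, which gives 15.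

**Step 6.** The bulky silyloxy groups may lower the enantioselectivity of the insertion, the diazo compound may be lost to azine formation, and some enantiopurity may also be lost in step 7 if the ring-opened cation loses the C3 proton reversibly. The fallback replaces reliance on catalysis by a classical resolution; it sets out from 13 and returns to 13. Scalemic 13 is esterified with (1S)-camphanoyl chloride (Et3N, DMAP, CH2Cl2) to the bis-camphanate F8. F8 is freed from its diastereomer by crystallisation or chromatography and cleaved with K2CO3 in MeOH to enantiopure 13.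

**Step 11.** Cyclisation may occur at the other ortho carbon (ortho to methoxy, para to the ester) and give the regioisomeric benzofuran, since both sites are electronically activated. The fallback fixes C3a by a carbonyl carbon; it sets out from 2 and returns at 24. Purchased 2-bromo-6-hydroxy-4-methoxybenzaldehyde F9 is alkylated with 2 (K2CO3, DMF) to ether F10. 3,5-Dimethoxyphenylmagnesium bromide gives carbinol F11 and MnO2 gives ketone F12. The phosphazene base P4-t-Bu deprotonates the benzylic ether CH2, the carbanion adds to the ketone, and acid-induced dehydration gives the 4-bromobenzofuran F13. Suzuki–Miyaura vinylation with potassium vinyltrifluoroborate (PdCl2(dppf), Cs2CO3, THF/H2O) gives 24.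

**Step 16.** Oxidative addition to the electron-rich bromide may be slow, and the hindered styrene 24 may insert with the wrong regiochemistry (1,1-diarylethene) or polymerise at the temperature needed. The fallback moves the alkene construction to an olefination and forms the aryl–alkenyl bond by Suzuki–Miyaura coupling; it sets out from 23 and returns at 25. Aldehyde 23 is treated with Cl2CHB(pin), CrCl2 and LiI in THF (Takai-type boron olefination) to give the (E)-alkenyl pinacol boronate F14. F14 is coupled with 15 (PdCl2(dppf), K3PO4, dioxane/H2O, 80 °C) to give 25.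

**Step 17.** Acid-triggered closure of the stilbene onto the 3,5-dioxygenated ring on C3 of ring A (a seven-membered Friedel–Crafts ring) or irreversible opening of a C2–O bond may compete before all eight ethers are cleaved, and the free nonaphenol may degrade on isolation. The fallback replaces electrophilic by nucleophilic dealkylation and isolates through an ester; it sets out from 25 and returns at 26. Compound 25 is heated with excess NaSEt in DMF (attack of thiolate at the methyl groups under basic conditions, no cations). The crude polyphenol is acetylated (Ac2O, pyridine) to the nonaacetate F15, which can be purified on silica. F15 is cleaved with K2CO3 in MeOH at 0 °C to give 26.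

## Further compounds

F1 | step 9 | (2R,3R)-3-{3,5-bis[(4-methoxybenzyl)oxy]phenyl}-5-bromo-2-(4-methoxyphenyl)-2,3-dihydro-1-benzofuran | Brc1ccc2c(c1)[C@@H](c1cc(OCc3ccc(OC)cc3)cc(OCc3ccc(OC)cc3)c1)[C@H](c1ccc(OC)cc1)O2
F2 | step 9 | 2-[(2R,3R)-5-bromo-2-(4-methoxyphenyl)-2,3-dihydro-1-benzofuran-3-yl]-4,6-bis[(4-methoxybenzyl)oxy]benzaldehyde | Brc1ccc2c(c1)[C@@H](c1cc(OCc3ccc(OC)cc3)cc(OCc3ccc(OC)cc3)c1C=O)[C@H](c1ccc(OC)cc1)O2
F3 | step 9 | {2-[(2R,3R)-5-bromo-2-(4-methoxyphenyl)-2,3-dihydro-1-benzofuran-3-yl]-4,6-bis[(4-methoxybenzyl)oxy]phenyl}(3,5-dimethoxyphenyl)methanol (carbinol epimers) | Brc1ccc2c(c1)[C@@H](c1cc(OCc3ccc(OC)cc3)cc(OCc3ccc(OC)cc3)c1C(O)c1cc(OC)cc(OC)c1)[C@H](c1ccc(OC)cc1)O2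
F4 | step 9 | {2-[(2R,3R)-5-bromo-2-(4-methoxyphenyl)-2,3-dihydro-1-benzofuran-3-yl]-4,6-bis[(4-methoxybenzyl)oxy]phenyl}(3,5-dimethoxyphenyl)methanone | Brc1ccc2c(c1)[C@@H](c1cc(OCc3ccc(OC)cc3)cc(OCc3ccc(OC)cc3)c1C(=O)c1cc(OC)cc(OC)c1)[C@H](c1ccc(OC)cc1)O2
F5 | step 9 | hydrazone of F4 | Brc1ccc2c(c1)[C@@H](c1cc(OCc3ccc(OC)cc3)cc(OCc3ccc(OC)cc3)c1C(=NN)c1cc(OC)cc(OC)c1)[C@H](c1ccc(OC)cc1)O2
F6 | step 9 | diazo compound from F5 | Brc1ccc2c(c1)[C@@H](c1cc(OCc3ccc(OC)cc3)cc(OCc3ccc(OC)cc3)c1C(=[N+]=[N-])c1cc(OC)cc(OC)c1)[C@H](c1ccc(OC)cc1)O2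
F7 | step 9 | (2R,3R)-5-bromo-3-{(2R,3S)-3-(3,5-dimethoxyphenyl)-6-[(4-methoxybenzyl)oxy]-2-(4-methoxyphenyl)-2,3-dihydro-1-benzofuran-4-yl}-2-(4-methoxyphenyl)-2,3-dihydro-1-benzofuran (ring C cis) | Brc1ccc2c(c1)[C@@H](c1cc(OCc3ccc(OC)cc3)cc3c1[C@H](c1cc(OC)cc(OC)c1)[C@H](c1ccc(OC)cc1)O3)[C@H](c1ccc(OC)cc1)O2
F8 | step 6 | bis[(1S,4R)-camphanate] of 13 | Brc1ccc2c(c1)[C@@H](c1cc(OC(=O)[C@@]34CC[C@@](C)(C(=O)O3)C4(C)C)cc(OC(=O)[C@@]34CC[C@@](C)(C(=O)O3)C4(C)C)c1)[C@H](c1ccc(OC)cc1)O2
F9 | step 11 | 2-bromo-6-hydroxy-4-methoxybenzaldehyde | O=Cc1c(O)cc(OC)cc1Br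
F10 | step 11 | 2-bromo-4-methoxy-6-[(4-methoxybenzyl)oxy]benzaldehyde | O=Cc1c(OCc2ccc(OC)cc2)cc(OC)cc1Br
F11 | step 11 | {2-bromo-4-methoxy-6-[(4-methoxybenzyl)oxy]phenyl}(3,5-dimethoxyphenyl)methanol (racemic) | OC(c1cc(OC)cc(OC)c1)c1c(OCc2ccc(OC)cc2)cc(OC)cc1Br
F12 | step 11 | {2-bromo-4-methoxy-6-[(4-methoxybenzyl)oxy]phenyl}(3,5-dimethoxyphenyl)methanone | O=C(c1cc(OC)cc(OC)c1)c1c(OCc2ccc(OC)cc2)cc(OC)cc1Br
F13 | step 11 | 4-bromo-3-(3,5-dimethoxyphenyl)-6-methoxy-2-(4-methoxyphenyl)-1-benzofuran | Brc1cc(OC)cc2oc(-c3ccc(OC)cc3)c(-c3cc(OC)cc(OC)c3)c12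
F14 | step 16 | 2-{(E)-2-[3-(3,5-dimethoxyphenyl)-6-methoxy-2-(4-methoxyphenyl)-1-benzofuran-4-yl]ethenyl}-4,4,5,5-tetramethyl-1,3,2-dioxaborolane | CC1(C)OB(/C=C/c2cc(OC)cc3oc(-c4ccc(OC)cc4)c(-c4cc(OC)cc(OC)c4)c23)OC1(C)C
F15 | step 17 | nonaacetate of 26 | CC(=O)Oc1ccc(-c2oc3cc(OC(C)=O)cc(/C=C/c4ccc5c(c4)[C@@H](c4cc(OC(C)=O)cc6c4[C@H](c4cc(OC(C)=O)cc(OC(C)=O)c4)[C@@H](c4ccc(OC(C)=O)cc4)O6)[C@H](c4ccc(OC(C)=O)cc4)O5)c3c2-c2cc(OC(C)=O)cc(OC(C)=O)c2)cc1
A1 | alternative 1 | 3-(3,5-dimethoxyphenyl)-6-ethoxy-2-(4-methoxyphenyl)-1-benzofuran-4-ol | CCOc1cc(O)c2c(c1)oc(-c1ccc(OC)cc1)c2-c1cc(OC)cc(OC)c1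
A2 | alternative 1 | 2-diazo-1-[4-(3,5-dimethoxyphenyl)-5-(4-methoxyphenyl)furan-2-yl]ethan-1-one | [N-]=[N+]=CC(=O)c1cc(-c2cc(OC)cc(OC)c2)c(-c2ccc(OC)cc2)o1
A3 | alternative 1 | ethoxyacetylene | CCOC#C
A4 | alternative 2 | {2-[(2R,3R)-5-bromo-2-(4-methoxyphenyl)-2,3-dihydro-1-benzofuran-3-yl]-6-hydroxy-4-methoxyphenyl}(3,5-dimethoxyphenyl)methanone | Brc1ccc2c(c1)[C@@H](c1cc(OC)cc(O)c1C(=O)c1cc(OC)cc(OC)c1)[C@H](c1ccc(OC)cc1)O2
A5 | alternative 2 | 3-[(2R,3R)-5-bromo-2-(4-methoxyphenyl)-2,3-dihydro-1-benzofuran-3-yl]-1-(3,5-dimethoxyphenyl)prop-2-yn-1-one | Brc1ccc2c(c1)[C@@H](C#CC(=O)c1cc(OC)cc(OC)c1)[C@H](c1ccc(OC)cc1)O2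
A6 | alternative 2 | 1,3-dimethoxy-1-(trimethylsilyloxy)buta-1,3-diene | C=C(OC)C=C(OC)O[Si](C)(C)C
A7 | alternative 3 | (2R,3R)-3-[(2S,3S)-3-(3,5-dimethoxyphenyl)-6-methoxy-2-(4-methoxyphenyl)-2,3-dihydro-1-benzofuran-4-yl]-2-(4-methoxyphenyl)-2,3-dihydro-1-benzofuran-5-ol | Oc1ccc2c(c1)[C@@H](c1cc(OC)cc3c1[C@H](c1cc(OC)cc(OC)c1)[C@@H](c1ccc(OC)cc1)O3)[C@H](c1ccc(OC)cc1)O2
A8 | alternative 3 | (2S,3S)-3-(3,5-dimethoxyphenyl)-6-methoxy-2-(4-methoxyphenyl)-4-[(E)-2-(4-methoxyphenyl)ethenyl]-2,3-dihydro-1-benzofuran | COc1ccc(/C=C/c2cc(OC)cc3c2[C@H](c2cc(OC)cc(OC)c2)[C@@H](c2ccc(OC)cc2)O3)cc1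
A9 | alternative 3 | 1,4-benzoquinone | O=C1C=CC(=O)C=C1
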